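The easy step was to lay the earlier runs beside the two flasks asked about.

common to all: Q 0.050 M

|  | D | Z | remark | time |
|---|---|---|---|---|
| ochre | 3.4 mM | 1 mol% | run made earlier |  |
| green | 7.5 mM | 1 mol% | run made earlier |  |
| violet | 5 mM | 2 mol% | run made earlier |  |
| Monday's | 5.00 mM | 1 mol% |  | 1.0 h |
| Sunday's | 5.00 mM | 1 mol% |  | 4.0 h |

| run | time / min | G / % | Q / % |
|---|---|---|---|
| ochre | 4.00 | 1.3 | 95.8 |
| ochre | 12.0 | 3.9 | 86.0 |
| ochre | 20.0 | 8.1 | 75.6 |
| ochre | 30.0 | 12.6 | 63.6 |
| ochre | 40.0 | 17.8 | 53.1 |
| ochre | 60.0 | 25.2 | 37.1 |
| ochre | 80.0 | 29.5 | 25.9 |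
| green | 6.00 | 2.2 | 92.4 |
| green | 8.00 | 1.9 | 90.5 |
| green | 12.0 | 3.4 | 85.0 |
| green | 20.0 | 6.8 | 75.7 |
| green | 30.0 | 13.1 | 64.4 |
| green | 50.0 | 20.4 | 46.3 |
| green | 80.0 | 26.5 | 28.7 |
| violet | 6.00 | 3.1 | 91.9 |
| violet | 10.0 | 5.9 | 86.0 |
| violet | 20.0 | 14.1 | 68.7 |
| violet | 40.0 | 31.3 | 42.8 |
| violet | 80.0 | 46.6 | 16.9 |

(scatter of a reading: 0.5 percentage points)

- the average divides the monomer in chains by the number of chains begun, living and dead together
- the earlier runs do not show the number of chains; that part of a forecast is a guess

- which of the two ends with the longer chains by the average number of monomer units in a chain (chains begun, living or dead) ("neither" if they lie within 10%) (Monday's / Sunday's / neither)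
- average number of monomer units in a chain (chains begun, living or dead) at the end, Monday's
- average number of monomer units in a chain (chains begun, living or dead) at the end, Sunday's

I began at the reading time that Monday's shares with the ochre run. At 60.0 min the ochre run held 25.2% of G, and the green run, read between its two nearest rows, about 22.4%. Monday's D lies 39.0% of the way from ochre to green, so I put its G at 24.1%.

The runs do not show chains, so I guessed one chain per Z started. I then divided G by the Z charge, both in percent of the Q charged, and got 24.1 for Monday's: the units per Z charged. On that guess the average length, the degree of polymerisation, is this count divided by the share of Z started.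

The violet row showed how far that count travels. At 80.0 min, the violet run, with Monday's D and 2 mol% of Z, gave 46.6% of G, against 28.3% interpolated for 1 mol%. Its units per Z charged were therefore 23.3 against 28.3, so I had to count afresh for each loading.

For Sunday's I used the Q column. Over the last stretch of ochre and green, interpolated to Monday's D, 36.9% of the Q lost became G. Interpolated the same way, about 27.0% of Q remained at 80.0 min. Assuming that this whole remainder reacted by 4.0 h and that the share held, I estimated G for Sunday's near 38.3%, or 38.3 units per Z charged, well above Monday's. I committed to Sunday's.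

The forecast also chose Sunday's, with 25.5 (21 to 33) for Monday's, above my figure, and 35 (28 to 47) for Sunday's, below mine: “Assuming one chain per Z is the guess.”

The flasks gave 26.1 for Monday's and 37.9 for Sunday's, so Sunday's ended longer.

    2 Q → E (k = 6.20 × 10⁻⁴ M⁻¹ min⁻¹)
    Q + Z → J + G (k = 1.30 M⁻¹ min⁻¹)
    J + D → X (k = 1.30 M⁻¹ min⁻¹)
    Q → L (k = 0.00950 min⁻¹)
    Q + J → G + J, rate k5*[J]*[Q] (k = 21.0 M⁻¹ min⁻¹)

Each Z that reacts begins one chain. Monday's still held 7.7% of its Z at the end, and dividing my 24.1 by the share started gives 26.1. A flask like Sunday's but with 2.5 mol% of Z ended with 59.8% of G, which is 23.9 units per Z charged. With 6.7% of its Z unstarted, that count becomes 25.6, and the flask's average length was 25.6.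

(The readings stem from a simulated flask from invented constants, noise included.)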